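**Retrosynthetic overview**
- The C4 aroyl ester and the C3 carbinol are released last. The γ-hydroxy enone (C4–OH, C5=C6, C7=O) is unmasked in one isomerisation from the α-epoxide of a C4=C5 alkene next to a C7 ketone.
- The seven-membered ring (C3a, C4, C5, C6, C7, C8, C8a) is the second ring. It is closed by metathesis at C4=C5 between the C3a vinyl group and a crotyl-derived C5–C6(–CH3) unit added to the C7 aldehyde.
- The strategy rests on the five-membered ring (C1, C2, C3, C3a, C8a). Its trans ring-fusion pair C3a (CH) and C8a (quaternary, methyl) are the β- and α-carbons of a 2-methylcyclopent-2-enone with C1 as carbonyl and the C3 oxygen as 4-oxy substituent. C3a–C4 (vinyl conjugate addition) and C8a–C8 (enolate prenylation) are therefore made trans in one pot on a purchased (S)-4-silyloxycyclopentenone, which supplies the first ring.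
- The purchased C3 oxygen centre is a relay: it sets C3a, then through C3a the C8a centre, then the C1 carbinol, and is afterwards oxidised and rebuilt as the isopropyl carbinol.

Key step: step 3

Remarks on the chemistry:
- Target numbering is used for all intermediates; β is the face of the C8a methyl group, α the face of H3a.
- Compound 15 (new secondary carbinol) and compounds 18–21 (C6, C7) are carried as diastereomeric mixtures, because these centres become trigonal in 16 and 22.
- The acetyl group lost in step 19 is counted as acetic acid.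

Step 1
Reactants: 1 (S)-4-(tert-butyldimethylsilyloxy)cyclopent-2-en-1-one
Product: 2 (S)-4-(tert-butyldimethylsilyloxy)-2-iodocyclopent-2-en-1-one
Conditions: I2, pyridine/CH2Cl2 (1:1), 0 °C to rt
Reagents that add atoms: iodine, II
Why: Johnson α-iodination of an enone (conjugate addition of pyridine, iodination of the enolate, elimination) puts iodine on the future C8a without touching the silyloxy stereocentre.

Step 2
Reactants: 2 (S)-4-(tert-butyldimethylsilyloxy)-2-iodocyclopent-2-en-1-one
Product: 3 (S)-4-(tert-butyldimethylsilyloxy)-2-methylcyclopent-2-en-1-one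
Conditions: MeZnCl, Pd(PPh3)4 (5 mol %), THF, 0 °C to rt
Reagents that add atoms: methylzinc chloride, C[Zn]Cl
Why: Negishi cross-coupling (oxidative addition of the C–I bond to zerovalent palladium, transmetalation from zinc, reductive elimination) installs the future C8a methyl group under conditions too mild to eliminate the γ-silyloxy group.

Step 3
Reactants: 3 (S)-4-(tert-butyldimethylsilyloxy)-2-methylcyclopent-2-en-1-one; 4 vinylmagnesium bromide; 5 prenyl bromide
Product: 7 all-trans cyclopentanone (C1 ketone; C8a β-methyl α-prenyl; C3a β-vinyl; C3 α-OTBS), via bromomagnesium enolate 6 (not isolated)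
Conditions: 4 (1.3 equiv), CuBr·SMe2 (10 mol %), THF, −78 to −40 °C; then HMPA, 5 (3 equiv), −78 to −20 °C; cold aq. NH4Cl quench
Reagents that add atoms: vinylmagnesium bromide (4), C=C[Mg]Br; prenyl bromide (5), CC(C)=CCBr
Why: Copper-catalysed 1,4-addition of the vinyl Grignard reagent (through the catalytic species (CH2=CH)2CuMgBr) gives the regiodefined enolate 6 spanning C1/C8a, which is C-alkylated in the same flask by SN2 attack on the primary carbon of prenyl bromide once HMPA has loosened the enolate aggregates; the closest known reaction type is the prostaglandin-style three-component coupling on 4-silyloxycyclopent-2-enones and the vicinal dialkylation of 2-methylcyclopent-2-enone. The step forms the C3a–C4 and C8a–C8 bonds and closes no ring, the five-membered ring arriving intact in 1. C3a is controlled by the C3 silyloxy group, which sends the vinyl group to the opposite (β) face, and the quaternary C8a is controlled by that new vinyl group, which steers the allylic bromide to the α face so that the methyl group ends up β and the two future seven-ring arms are trans. The selectivity needed is C-alkylation at C8a ahead of proton transfer that would shift the enolate to C2 and expel silanolate from C3; the tetrasubstituted enolate formed directly by the conjugate addition, the high reactivity of an allylic bromide in THF/HMPA and the cold quench secure it.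

Step 4
Reactants: 7 all-trans cyclopentanone with C3 α-OTBS
Product: 8 β-hydroxy ketone (C1 ketone; C3 α-OH; C3a β-vinyl; C8a β-methyl, α-prenyl)
Conditions: HF·pyridine, pyridine, THF, 0 °C to rt
Reagents that add atoms: none
Why: Fluoride-mediated desilylation under buffered, weakly acidic conditions frees the C3 hydroxyl without dehydrating the β-hydroxy ketone or touching the alkenes.

Step 5
Reactants: 8 β-hydroxy ketone
Product: 9 anti-1,3-diol (C1 β-OH; C3 α-OH; C3a β-vinyl; C8a β-methyl, α-prenyl)
Conditions: Me4NBH(OAc)3, MeCN/AcOH (1:1), −30 to −20 °C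
Reagents that add atoms: none
Why: In this Evans–Saksena hydroxyl-directed reduction the C3 hydroxyl binds boron and the alkoxyborohydride delivers hydride intramolecularly to the α face of the C1 carbonyl, so the new C1 hydroxyl is β, anti to the C3 hydroxyl and cis to the C8a methyl group.

Step 6
Reactants: 9 anti-1,3-diol
Product: 10 transposed ketol (C1 β-OH; C3 ketone; C3a β-vinyl; C8a β-methyl, α-prenyl)
Conditions: TEMPO (0.2 equiv), PhI(OAc)2 (1.1 equiv), CH2Cl2, 0 °C to rt, stopped at full mono-oxidation
Reagents that add atoms: none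
Why: Oxoammonium (TEMPO/PhI(OAc)2) oxidation is very sensitive to steric hindrance, so the C3 carbinol flanked by CH2 and CH should be oxidised well before the neopentylic C1 carbinol next to the quaternary C8a, and the non-basic medium spares the allylic C3a–H of the new ketone.

Step 7
Reactants: 10 transposed ketol; 11 isopropylmagnesium chloride
Product: 12 diol (C1 β-OH; C3 β-OH, α-isopropyl; C3a β-vinyl; C8a β-methyl, α-prenyl)
Conditions: LaCl3·2LiCl (1.1 equiv), THF, rt; then 11 (3.5 equiv), −20 to 0 °C; aq. NH4Cl
Reagents that add atoms: isopropylmagnesium chloride (11), CC(C)[Mg]Cl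
Why: In this lanthanide-promoted Grignard 1,2-addition the oxophilic, weakly basic organolanthanum species suppresses enolisation at C3a and β-hydride reduction, the first equivalent is spent on the C1 alkoxide, and isopropyl enters C3 on the α face anti to the adjacent β-vinyl group, leaving the hydroxyl β.

Step 8
Reactants: 12 diol
Product: 13 C1 acetate with free tertiary C3 hydroxyl
Conditions: Ac2O, DMAP (cat.), pyridine, CH2Cl2, rt
Reagents that add atoms: acetic anhydride, CC(=O)OC(C)=O
Why: DMAP-catalysed acylation takes the secondary C1 hydroxyl, while the tertiary C3 carbinol next to the isopropyl group is too hindered to react at room temperature.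

Step 9
Reactants: 13 C1 acetate
Product: 14 C1 acetate, C3 triethylsilyl ether
Conditions: TESOTf, 2,6-lutidine, CH2Cl2, −78 to 0 °C
Reagents that add atoms: triethylsilyl triflate, CC[Si](CC)(CC)OS(=O)(=O)C(F)(F)F
Why: Silylation with a silyl triflate and a hindered base is the standard way to cap a tertiary alcohol; the resulting bulky β-silyloxy group later helps to screen the β face of C4.

Step 10
Reactants: 14 C1 acetate, C3 triethylsilyl ether
Product: 15 prenyl-derived vicinal diol (side chain CH2–CH(OH)–C(OH)(CH3)2 on C8a; epimers at the secondary carbinol)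
Conditions: OsO4 (2 mol %), N-methylmorpholine N-oxide (1.1 equiv), acetone/H2O, 0 °C
Reagents that add atoms: N-methylmorpholine N-oxide, C[N+]1([O-])CCOCC1; water, O
Why: In this Upjohn dihydroxylation the electron-rich trisubstituted prenyl alkene reacts with OsO4 much faster than the monosubstituted vinyl group, which is in addition wedged between the fully substituted C3 and C8a.

Step 11
Reactants: 15 prenyl-derived vicinal diol
Product: 16 C7 aldehyde (CH2–CHO on C8a; C1 β-OAc; C3 β-OTES; C3a β-vinyl)
Conditions: NaIO4, THF/pH 7 buffer, 0 °C to rt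
Reagents that add atoms: none
Why: Periodate glycol cleavage at neutral pH removes the three terminal carbons as acetone and leaves C7 as an aldehyde, with the acetate and silyl ether intact.

Step 12
Reactants: 16 C7 aldehyde; 17 (E)-crotylboronic acid pinacol ester
Product: 18 metathesis diene (C7 carbinol, C6 methyl, terminal C5 alkene; C6/C7 anti, mixture with respect to the ring)
Conditions: 17 (1.5 equiv), toluene, rt to 40 °C; aq. NaHCO3 work-up
Reagents that add atoms: (E)-crotylboronic acid pinacol ester (17), C/C=C/CB1OC(C)(C)C(C)(C)O1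
Why: Crotylboration through a closed chair (Zimmerman–Traxler) transition state joins C7 to the γ-carbon of the crotyl unit and gives the branched homoallylic alcohol; the two new centres need no control because both are erased later.

Step 13
Reactants: 18 metathesis diene
Product: 19 trans-fused hydroazulene (C4=C5 alkene; C6 methyl; C7 carbinol; C6/C7 mixed)
Conditions: second-generation Grubbs catalyst (H2IMes)(PCy3)Cl2Ru=CHPh (5 mol %), CH2Cl2 (5 mM), 40 °C
Reagents that add atoms: none
Why: In this ring-closing olefin metathesis the ruthenium carbene loads on the unhindered C5 terminal alkene and closes onto the hindered C3a vinyl group with loss of ethene, giving the cis C4=C5 alkene of the seven-membered ring; the free C7 hydroxyl is tolerated.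

Step 14
Reactants: 19 trans-fused hydroazulene
Product: 20 4α,5α-epoxide (C7 carbinol; C6/C7 mixed)
Conditions: dimethyldioxirane (acetone solution), CH2Cl2, −20 to 0 °C
Reagents that add atoms: dimethyldioxirane, CC1(C)OO1
Why: In this dioxirane epoxidation the β face of C4=C5 is screened by the axial C8a methyl group and by the C3 triethylsilyloxy group lying syn to C4, so oxygen should arrive on the α face (that of H3a) and fix the C4–O bond α.

Step 15
Reactants: 20 4α,5α-epoxide
Product: 21 β,γ-epoxy ketone (C7 ketone; 4α,5α-epoxide; C6 mixed), used crude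
Conditions: Dess–Martin periodinane, NaHCO3, CH2Cl2, 0 °C to rt
Reagents that add atoms: none
Why: Buffered Dess–Martin oxidation converts the C7 carbinol into the ketone under neutral conditions that leave the epoxide, acetate and silyl ether untouched.

Step 16
Reactants: 21 β,γ-epoxy ketone
Product: 22 γ-hydroxy enone (C4 α-OH; C5=C6 with C6 methyl; C7 ketone; C3 β-OTES; C1 β-OAc)
Conditions: Et3N, CH2Cl2, 0 °C to rt
Reagents that add atoms: none
Why: In this base-induced E1cB isomerisation of a β,γ-epoxy ketone, deprotonation at C6 and cleavage of the C5–O bond leave the C4–O bond untouched (α retained), and both C6 epimers converge on the single C5=C6 enone.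

Step 17
Reactants: 22 γ-hydroxy enone; 23 4-acetoxybenzoic acid
Product: 25 protected target (C4 α-4-acetoxybenzoate; C3 β-OTES; C1 β-OAc), via 4-acetoxybenzoyl chloride 24 (not isolated)
Conditions: 23, (COCl)2, DMF (cat.), CH2Cl2, 0 °C to rt, evaporate; then 22, Et3N, DMAP, CH2Cl2, 0 °C to rt
Reagents that add atoms: 4-acetoxybenzoic acid (23), CC(=O)Oc1ccc(cc1)C(=O)O; oxalyl chloride, ClC(=O)C(Cl)=O (supplies only the chlorine of 24)
Why: DMAP-catalysed acylation by an acid chloride esterifies the hindered allylic C4 hydroxyl with retention, the only free hydroxyl in 22.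

Step 18
Reactants: 25 protected target
Product: 26 C3 carbinol with the C4 4-acetoxybenzoate still acetylated
Conditions: HF·pyridine, pyridine, THF, 0 °C to rt
Reagents that add atoms: none
Why: Fluoride-mediated desilylation removes the tertiary triethylsilyl ether under buffered conditions that leave the three esters and the enone untouched.

Step 19
Reactants: 26 C3 carbinol with aryl acetate
Product: 27 target CNP0087181.7
Conditions: NH4OAc, MeOH/H2O (4:1), rt
Reagents that add atoms: none
Why: In this chemoselective solvolysis the aryl acetate, with its phenoxide leaving group, is far more reactive than the secondary C1 acetate or the C4 aroyl ester, so near-neutral NH4OAc removes it alone.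

**Compound list**
1 | (S)-4-(tert-butyldimethylsilyloxy)cyclopent-2-en-1-one | O=C1C=C[C@@H](O[Si](C)(C)C(C)(C)C)C1 | starting material
2 | (S)-4-(tert-butyldimethylsilyloxy)-2-iodocyclopent-2-en-1-one | O=C1C(I)=C[C@@H](O[Si](C)(C)C(C)(C)C)C1 | intermediate
3 | (S)-4-(tert-butyldimethylsilyloxy)-2-methylcyclopent-2-en-1-one | CC1=C[C@@H](O[Si](C)(C)C(C)(C)C)CC1=O | intermediate
4 | vinylmagnesium bromide | C=C[Mg]Br | starting material
5 | prenyl bromide (1-bromo-3-methylbut-2-ene) | CC(C)=CCBr | starting material
6 | bromomagnesium C1/C8a enolate with C3a β-vinyl and C3 α-OTBS | Br[Mg]OC1=C(C)[C@H](C=C)[C@@H](O[Si](C)(C)C(C)(C)C)C1 | intermediate (not isolated)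
7 | (4S)-4-(tert-butyldimethylsilyloxy)-2-methyl-2-prenyl-3-vinylcyclopentan-1-one, vinyl trans to both the silyloxy and the prenyl group (C8a β-methyl, α-prenyl; C3a β-vinyl; C3 α-OTBS) | O=C1C[C@H](O[Si](C)(C)C(C)(C)C)[C@@H](C=C)[C@]1(C)CC=C(C)C | intermediate
8 | desilylated β-hydroxy ketone (C1 ketone, C3 α-OH) | O=C1C[C@H](O)[C@@H](C=C)[C@]1(C)CC=C(C)C | intermediate
9 | anti-1,3-diol (C1 β-OH, C3 α-OH) | O[C@H]1C[C@H](O)[C@@H](C=C)[C@]1(C)CC=C(C)C | intermediate
10 | transposed ketol (C1 β-OH, C3 ketone) | O[C@H]1CC(=O)[C@@H](C=C)[C@]1(C)CC=C(C)C | intermediate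
11 | isopropylmagnesium chloride | CC(C)[Mg]Cl | starting material
12 | diol with tertiary C3 carbinol (C3 β-OH, α-isopropyl; C1 β-OH) | O[C@H]1C[C@](O)(C(C)C)[C@@H](C=C)[C@]1(C)CC=C(C)C | intermediate
13 | C1 acetate, free C3 carbinol | CC(=O)O[C@H]1C[C@](O)(C(C)C)[C@@H](C=C)[C@]1(C)CC=C(C)C | intermediate
14 | C1 acetate, C3 triethylsilyl ether | CC(=O)O[C@H]1C[C@](O[Si](CC)(CC)CC)(C(C)C)[C@@H](C=C)[C@]1(C)CC=C(C)C | intermediate
15 | prenyl-derived vicinal diol (epimers at the secondary carbinol) | CC(=O)O[C@H]1C[C@](O[Si](CC)(CC)CC)(C(C)C)[C@@H](C=C)[C@]1(C)CC(O)C(C)(C)O | intermediate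
16 | C7 aldehyde | CC(=O)O[C@H]1C[C@](O[Si](CC)(CC)CC)(C(C)C)[C@@H](C=C)[C@]1(C)CC=O | intermediate
17 | (E)-crotylboronic acid pinacol ester | C/C=C/CB1OC(C)(C)C(C)(C)O1 | starting material
18 | metathesis diene, C7 homoallylic alcohol (C6/C7 anti, mixed with respect to the ring) | CC(=O)O[C@H]1C[C@](O[Si](CC)(CC)CC)(C(C)C)[C@@H](C=C)[C@]1(C)CC(O)C(C)C=C | intermediate
19 | trans-fused hydroazulene with C4=C5 alkene and C7 carbinol (C6/C7 mixed) | CC(=O)O[C@H]1C[C@](O[Si](CC)(CC)CC)(C(C)C)[C@H]2C=CC(C)C(O)C[C@]12C | intermediate
20 | 4α,5α-epoxide of 19 | CC(=O)O[C@H]1C[C@](O[Si](CC)(CC)CC)(C(C)C)[C@H]2[C@@H]3O[C@@H]3C(C)C(O)C[C@]12C | intermediate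
21 | β,γ-epoxy ketone (C7 ketone, 4α,5α-epoxide, C6 mixed) | CC(=O)O[C@H]1C[C@](O[Si](CC)(CC)CC)(C(C)C)[C@H]2[C@@H]3O[C@@H]3C(C)C(=O)C[C@]12C | intermediate
22 | γ-hydroxy enone with C4 α-OH | CC(=O)O[C@H]1C[C@](O[Si](CC)(CC)CC)(C(C)C)[C@H]2[C@H](O)C=C(C)C(=O)C[C@]12C | intermediate
23 | 4-acetoxybenzoic acid | CC(=O)Oc1ccc(cc1)C(=O)O | starting material
24 | 4-acetoxybenzoyl chloride | CC(=O)Oc1ccc(cc1)C(Cl)=O | intermediate (not isolated)
25 | protected target: C4 α-4-acetoxybenzoate, C3 triethylsilyl ether | CC(=O)O[C@H]1C[C@](O[Si](CC)(CC)CC)(C(C)C)[C@H]2[C@H](OC(=O)c3ccc(OC(C)=O)cc3)C=C(C)C(=O)C[C@]12C | intermediate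
26 | C3 carbinol, aryl acetate retained | CC(=O)O[C@H]1C[C@](O)(C(C)C)[C@H]2[C@H](OC(=O)c3ccc(OC(C)=O)cc3)C=C(C)C(=O)C[C@]12C | intermediate
27 | CNP0087181.7 | CC(=O)O[C@H]1C[C@](O)(C(C)C)[C@H]2[C@H](OC(=O)c3ccc(O)cc3)C=C(C)C(=O)C[C@]12C | target

**Step count**
Total: 19 steps. Longest linear sequence: 19 steps, from 1 to 27; all other starting materials enter as purchased reagents.

**Steps most likely to fail**

Step 3. Alkylation of the hindered tetrasubstituted magnesium enolate may be slow. Proton exchange with the product would then move the enolate to C2, where the C3 silyloxy group is lost by β-elimination or a second prenylation occurs. Fallback, setting out from 3 and returning at 7: the copper-catalysed addition of 4 is run with Me3SiCl present, so that the enolate is captured and isolated as the trimethylsilyl enol ether F1. MeLi in THF at 0 °C then releases the salt-free lithium enolate F2, which is alkylated at C8a with prenyl bromide 5 and HMPA at −78 °C to give 7.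

Step 6. Discrimination between the two secondary carbinols may be incomplete, giving C1 oxidation or the 1,3-diketone, and the β-hydroxy ketone may dehydrate on prolonged exposure. Fallback, setting out from 9 and returning at 12: the sites are told apart by protection instead of by the oxidant.
- Et3SiCl and imidazole at −40 °C silylate only the unhindered C3 hydroxyl to give the C3 triethylsilyl ether F3.
- TBSOTf and 2,6-lutidine cap C1 to give the bis-silyl ether F4.
- PPTS in MeOH removes the triethylsilyl group alone to give the C1-protected C3 carbinol F5.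
- Dess–Martin periodinane gives the C3 ketone F6.
- Isopropylmagnesium chloride 11 with LaCl3·2LiCl gives the tertiary carbinol F7.
- HF·pyridine frees the C1 hydroxyl and delivers 12.

Step 14. Facial selectivity may be poor across the C6/C7 diastereomers of 19, so that oxygen enters partly or mainly from the β face and C4 ends up epimeric. Fallback, setting out from 19 and returning at 25: the β-epoxide F8 is taken through the same oxidation and base treatment, by way of the β-epoxy ketone F9, to the 4-epi γ-hydroxy enone F10. The configuration is then corrected in the esterification itself: a Mitsunobu reaction of F10 with 4-acetoxybenzoic acid 23 (PPh3, diisopropyl azodicarboxylate, THF, 0 °C) inverts C4 and gives 25 directly.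

**Further compounds**
F1 | step 3 | trimethylsilyl enol ether of the conjugate adduct (C1–OSiMe3, C1=C8a; C3a β-vinyl; C3 α-OTBS) | C[Si](C)(C)OC1=C(C)[C@H](C=C)[C@@H](O[Si](C)(C)C(C)(C)C)C1
F2 | step 3 | lithium C1/C8a enolate | [Li]OC1=C(C)[C@H](C=C)[C@@H](O[Si](C)(C)C(C)(C)C)C1
F3 | step 6 | C3 α-triethylsilyl ether, C1 β-OH | O[C@H]1C[C@H](O[Si](CC)(CC)CC)[C@@H](C=C)[C@]1(C)CC=C(C)C
F4 | step 6 | C1 β-OTBS, C3 α-OTES bis-silyl ether | CC(C)(C)[Si](C)(C)O[C@H]1C[C@H](O[Si](CC)(CC)CC)[C@@H](C=C)[C@]1(C)CC=C(C)C
F5 | step 6 | C1 β-OTBS, C3 α-OH | CC(C)(C)[Si](C)(C)O[C@H]1C[C@H](O)[C@@H](C=C)[C@]1(C)CC=C(C)C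
F6 | step 6 | C1 β-OTBS, C3 ketone | CC(C)(C)[Si](C)(C)O[C@H]1CC(=O)[C@@H](C=C)[C@]1(C)CC=C(C)C
F7 | step 6 | C1 β-OTBS, C3 β-OH α-isopropyl carbinol | CC(C)(C)[Si](C)(C)O[C@H]1C[C@](O)(C(C)C)[C@@H](C=C)[C@]1(C)CC=C(C)C
F8 | step 14 | 4β,5β-epoxide of 19 | CC(=O)O[C@H]1C[C@](O[Si](CC)(CC)CC)(C(C)C)[C@H]2[C@H]3O[C@H]3C(C)C(O)C[C@]12C
F9 | step 14 | β,γ-epoxy ketone with 4β,5β-epoxide | CC(=O)O[C@H]1C[C@](O[Si](CC)(CC)CC)(C(C)C)[C@H]2[C@H]3O[C@H]3C(C)C(=O)C[C@]12C
F10 | step 14 | 4-epi γ-hydroxy enone (C4 β-OH) | CC(=O)O[C@H]1C[C@](O[Si](CC)(CC)CC)(C(C)C)[C@H]2[C@@H](O)C=C(C)C(=O)C[C@]12C
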